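**Strategy.** Ring C (the 4-bromo-2-iodophenoxy ring) carries its ether oxygen at C1 and iodine at C2, with bromine at C4 para to the oxygen. This is the pattern left when 4-bromobenzyne takes an oxygen nucleophile at one aryne carbon and an iodine electrophile at the other. The route therefore forms the ring B–O–ring C bond and the C–I bond in a single three-component operation. The precursor is the fully brominated ring A–B diaryl ether phenol, 2,3,4-tribromo-6-(2,4-dibromo-6-methoxyphenoxy)phenol, built by SNAr, Dakin-type oxidation and bromination. The ring A oxygen travels as a methyl ether, which is cleaved and sulfated at the end.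

Key step: step 7

Remark on ring labels: ring A is the sulfated 3,5-dibromophenyl ring, ring B the central tribromo ring, ring C the 4-bromo-2-iodophenoxy ring.

Remark on starting materials: a second bromination of guaiacol can enter para to the methoxy group as well as ortho to the hydroxyl. To exclude that isomer, the route starts from commercial 2-bromo-6-methoxyphenol. The aryne precursor is made from commercial 4-bromo-2-iodophenol so that halogen–lithium exchange is chemoselective for iodine.

Assumption: the target is drawn as the free aryl hydrogen sulfate, so the last step is written to deliver that acid; in practice it would be stored as its sodium salt.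

**Step 1**
Reactants: 1 2-bromo-6-methoxyphenol
Product: 2 2,4-dibromo-6-methoxyphenol
Conditions: NBS (1.0 equiv), MeCN, 0 °C → rt
Reagents that add atoms: N-bromosuccinimide (NBS), O=C1CCC(=O)N1Br
Why: Electrophilic aromatic bromination directed by the free hydroxyl, whose one ortho site is already brominated and the other carries the methoxy group, so bromine should enter only at C4 (para to OH) and fix the ring A pattern.

**Step 2**
Reactants: 2 2,4-dibromo-6-methoxyphenol; 3 5-bromo-2-fluorobenzaldehyde
Product: 4 5-bromo-2-(2,4-dibromo-6-methoxyphenoxy)benzaldehyde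
Conditions: K2CO3, DMAc, 120 °C
Reagents that add atoms: none
Why: Nucleophilic aromatic substitution (SNAr) in which the ortho formyl group activates the C–F bond toward the phenoxide, while the unactivated aryl bromides should stay untouched.

**Step 3**
Reactants: 4 5-bromo-2-(2,4-dibromo-6-methoxyphenoxy)benzaldehyde
Product: 6 5-bromo-2-(2,4-dibromo-6-methoxyphenoxy)phenol, via aryl formate 5 (not isolated)
Conditions: mCPBA, CH2Cl2, rt; then K2CO3, MeOH, rt
Reagents that add atoms: meta-chloroperoxybenzoic acid (mCPBA), O=C(OO)c1cccc(Cl)c1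
Why: Baeyer–Villiger (Dakin-type) oxidation in which the aryl group bearing the ortho aryloxy donor migrates to oxygen to give the formate, which mild methanolysis should convert into the phenol; aryl bromides and ethers are inert to the peracid.

**Step 4**
Reactants: 6 5-bromo-2-(2,4-dibromo-6-methoxyphenoxy)phenol
Product: 8 2,3,4-tribromo-6-(2,4-dibromo-6-methoxyphenoxy)phenol, via para-monobromide 7 (not isolated)
Conditions: Br2 (2.1 equiv), AcOH–CH2Cl2, 0 °C → rt
Reagents that add atoms: bromine, BrBr
Why: Electrophilic bromination steered by the free phenol to its only open para and ortho positions (C4 and C6 of 6, on either side of the existing bromine); ring A is a dibrominated aryl ether and far less reactive, so two equivalents should stop at the contiguous tribromide.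

**Step 5**
Reactants: 9 4-bromo-2-iodophenol
Product: 10 (4-bromo-2-iodophenoxy)trimethylsilane
Conditions: HMDS, THF, 65 °C; concentrate
Reagents that add atoms: hexamethyldisilazane (HMDS), C[Si](C)(C)N[Si](C)(C)C
Why: O-Silylation of the phenol, driven by loss of ammonia, should give the silyl ether needed for the silyl shift in step 6 without aqueous work-up.

**Step 6**
Reactants: 10 (4-bromo-2-iodophenoxy)trimethylsilane
Product: 13 4-bromo-2-(trimethylsilyl)phenyl trifluoromethanesulfonate, via aryllithium 11 (not isolated), via lithium phenoxide 12 (not isolated)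
Conditions: n-BuLi (1.05 equiv), THF, −100 → −80 °C; then Tf2O, −100 °C → rt
Reagents that add atoms: trifluoromethanesulfonic anhydride (Tf2O), O=S(=O)(OS(=O)(=O)C(F)(F)F)C(F)(F)F
Why: Iodine–lithium exchange is much faster than bromine–lithium exchange, so only the ortho carbon is metalated; 1,3 O→C silyl migration (retro-Brook rearrangement) then gives the ortho-silyl phenoxide, which O-triflation should convert into the ortho-silylaryl triflate.

**Step 7**
Reactants: 8 2,3,4-tribromo-6-(2,4-dibromo-6-methoxyphenoxy)phenol; 13 4-bromo-2-(trimethylsilyl)phenyl trifluoromethanesulfonate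
Product: 17 bromoiesol B methyl ether, 1,2,3-tribromo-4-(4-bromo-2-iodophenoxy)-5-(2,4-dibromo-6-methoxyphenoxy)benzene, via potassium phenoxide 14 (not isolated), via 4-bromobenzyne 15 (not isolated), via arylpotassium adduct 16 (not isolated)
Conditions: KH, THF, 0 °C; then C6F13I (5 equiv), KF, 18-crown-6, 13 (2 equiv, slow addition), 0 °C → rt, dark
Reagents that add atoms: perfluorohexyl iodide, FC(F)(F)C(F)(F)C(F)(F)C(F)(F)C(F)(F)C(F)(F)I
Why: Proposed new method: fluoride attacks silicon of 13 and triflate departs to release 4-bromobenzyne 15; the oxygen of phenoxide 14 adds to the aryne carbon para to bromine, and the aryl anion 16 formed at the neighbouring carbon abstracts iodine from the perfluoroalkyl iodide, so the ring B–O–ring C bond and the C–I bond should form in one flask with no transition metal that could insert into C–Br or C–I bonds. The closest known reaction type is the fluoride-triggered three-component coupling of ortho-silylaryl triflate-derived arynes, in which a heteroatom nucleophile adds and the aryl anion is intercepted by an electrophilic halogen donor such as a perfluoroalkyl iodide; the new element is a weakly nucleophilic polybromophenoxide with both ortho positions substituted. No ring is formed and no stereocenter is created. Regioselectivity is required and rests on the inductive effect of bromine, which stabilises developing negative charge at the aryne carbon meta to it and so sends oxygen to the para carbon; the bias is modest, and the 5-bromo-2-iodophenoxy isomer would have to be removed by chromatography. Chemoselectivity is also required: iodine transfer must outrun protonation and bromine abstraction from ring B, which the proton-free medium (phenoxide made with KH, no carbonate or alcohol), the excess of iodine donor and the slow addition of 13 are meant to secure, while the substituted ortho and para positions of 14 block C-arylation and C-iodination.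

**Step 8**
Reactants: 17 bromoiesol B methyl ether
Product: 19 bromoiesol B, 3,5-dibromo-2-[3,4,5-tribromo-2-(4-bromo-2-iodophenoxy)phenoxy]phenol, via aryloxydibromoborane 18 (not isolated)
Conditions: BBr3, CH2Cl2, −78 °C → rt; then H2O
Reagents that add atoms: none
Why: Lewis acid-mediated cleavage of the aryl methyl ether, in which bromide attacks the methyl carbon of the boron-complexed ether; the diaryl ether linkages offer no sp3 carbon for this attack and the aryl halides are inert, so only the methyl group should be lost.

**Step 9**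
Reactants: 19 bromoiesol B
Product: 21 bromoiesol B sulfate, 3,5-dibromo-2-[3,4,5-tribromo-2-(4-bromo-2-iodophenoxy)phenoxy]phenyl hydrogen sulfate, via pyridinium sulfate 20 (not isolated)
Conditions: SO3·pyridine, pyridine, 50 °C; then cation-exchange resin (H+ form), MeOH–H2O, 0 °C
Reagents that add atoms: sulfur trioxide–pyridine complex, O=S(=O)([O-])[n+]1ccccc1
Why: O-Sulfonation of the only hydroxyl group by the SO3·pyridine complex should give the pyridinium aryl sulfate, and cold exchange of the cation for a proton releases the aryl hydrogen sulfate.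

**Compound list**

1 | 2-bromo-6-methoxyphenol | COc1cccc(Br)c1O | starting material
2 | 2,4-dibromo-6-methoxyphenol | COc1cc(Br)cc(Br)c1O | intermediate
3 | 5-bromo-2-fluorobenzaldehyde | O=Cc1cc(Br)ccc1F | starting material
4 | 5-bromo-2-(2,4-dibromo-6-methoxyphenoxy)benzaldehyde | COc1cc(Br)cc(Br)c1Oc1ccc(Br)cc1C=O | intermediate
5 | 5-bromo-2-(2,4-dibromo-6-methoxyphenoxy)phenyl formate | COc1cc(Br)cc(Br)c1Oc1ccc(Br)cc1OC=O | intermediate
6 | 5-bromo-2-(2,4-dibromo-6-methoxyphenoxy)phenol | COc1cc(Br)cc(Br)c1Oc1ccc(Br)cc1O | intermediate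
7 | 4,5-dibromo-2-(2,4-dibromo-6-methoxyphenoxy)phenol | COc1cc(Br)cc(Br)c1Oc1cc(Br)c(Br)cc1O | intermediate
8 | 2,3,4-tribromo-6-(2,4-dibromo-6-methoxyphenoxy)phenol | COc1cc(Br)cc(Br)c1Oc1cc(Br)c(Br)c(Br)c1O | intermediate
9 | 4-bromo-2-iodophenol | Oc1ccc(Br)cc1I | starting material
10 | (4-bromo-2-iodophenoxy)trimethylsilane | C[Si](C)(C)Oc1ccc(Br)cc1I | intermediate
11 | [5-bromo-2-(trimethylsilyloxy)phenyl]lithium | [Li]c1cc(Br)ccc1O[Si](C)(C)C | intermediate
12 | lithium 4-bromo-2-(trimethylsilyl)phenoxide | [Li+].[O-]c1ccc(Br)cc1[Si](C)(C)C | intermediate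
13 | 4-bromo-2-(trimethylsilyl)phenyl trifluoromethanesulfonate | C[Si](C)(C)c1cc(Br)ccc1OS(=O)(=O)C(F)(F)F | intermediate
14 | potassium 2,3,4-tribromo-6-(2,4-dibromo-6-methoxyphenoxy)phenoxide | COc1cc(Br)cc(Br)c1Oc1cc(Br)c(Br)c(Br)c1[O-].[K+] | intermediate
15 | 4-bromobenzyne (4-bromo-1,2-didehydrobenzene) | BrC1=CC#CC=C1 | intermediate
16 | {5-bromo-2-[2,3,4-tribromo-6-(2,4-dibromo-6-methoxyphenoxy)phenoxy]phenyl}potassium | COc1cc(Br)cc(Br)c1Oc1cc(Br)c(Br)c(Br)c1Oc1ccc(Br)cc1[K] | intermediate
17 | bromoiesol B methyl ether, 1,2,3-tribromo-4-(4-bromo-2-iodophenoxy)-5-(2,4-dibromo-6-methoxyphenoxy)benzene | COc1cc(Br)cc(Br)c1Oc1cc(Br)c(Br)c(Br)c1Oc1ccc(Br)cc1I | intermediate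
18 | dibromo{3,5-dibromo-2-[3,4,5-tribromo-2-(4-bromo-2-iodophenoxy)phenoxy]phenoxy}borane | BrB(Br)Oc1cc(Br)cc(Br)c1Oc1cc(Br)c(Br)c(Br)c1Oc1ccc(Br)cc1I | intermediate
19 | bromoiesol B, 3,5-dibromo-2-[3,4,5-tribromo-2-(4-bromo-2-iodophenoxy)phenoxy]phenol | Oc1cc(Br)cc(Br)c1Oc1cc(Br)c(Br)c(Br)c1Oc1ccc(Br)cc1I | intermediate
20 | pyridinium 3,5-dibromo-2-[3,4,5-tribromo-2-(4-bromo-2-iodophenoxy)phenoxy]phenyl sulfate | [O-]S(=O)(=O)Oc1cc(Br)cc(Br)c1Oc1cc(Br)c(Br)c(Br)c1Oc1ccc(Br)cc1I.c1cc[nH+]cc1 | intermediate
21 | bromoiesol B sulfate, 3,5-dibromo-2-[3,4,5-tribromo-2-(4-bromo-2-iodophenoxy)phenoxy]phenyl hydrogen sulfate | O=S(=O)(O)Oc1cc(Br)cc(Br)c1Oc1cc(Br)c(Br)c(Br)c1Oc1ccc(Br)cc1I | target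

**Step count and risks**

Total step count: 9. Longest linear sequence: 7 steps (steps 1, 2, 3, 4, 7, 8, 9, from compound 1); the aryne precursor branch (steps 5 and 6) joins at step 7.

Steps most likely to fail:

Step 7 (the proposed method). Addition of the hindered, weakly nucleophilic phenoxide may be too slow to compete with consumption of the aryne by fluoride or by self-reaction. The aryl anion may be protonated, or may take bromine from ring B, before it meets the iodine donor. Oxygen may add across the aryne with poor regiocontrol, and the fluoroalkene released from the iodine donor may capture phenoxide. The fallback uses known chemistry, sets out from 8 and returns to the route at 17. Phenol 8 is arylated by SNAr with 4-bromo-1-fluoro-2-nitrobenzene (K2CO3, DMF, 80 °C) to give 1,2,3-tribromo-4-(4-bromo-2-nitrophenoxy)-5-(2,4-dibromo-6-methoxyphenoxy)benzene F1. The nitro group is reduced with Fe powder and NH4Cl in EtOH–H2O, which leaves aryl bromides alone, to give 5-bromo-2-[2,3,4-tribromo-6-(2,4-dibromo-6-methoxyphenoxy)phenoxy]aniline F2. Diazotisation with NaNO2 and p-TsOH in MeCN then gives 5-bromo-2-[2,3,4-tribromo-6-(2,4-dibromo-6-methoxyphenoxy)phenoxy]benzenediazonium 4-methylbenzenesulfonate F3, which KI in the same flask should convert into 17 (Sandmeyer-type iodination). The substitution pattern of ring C is then fixed by the fluoronitroarene and not by the aryne.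

Step 3. Hydride migration may compete with aryl migration and over-oxidise the aldehyde to the benzoic acid, because ring B of 4 carries only one donor and a bromine. The fallback sets out from 2 and returns at 6. SNAr of 2 with 1-(5-bromo-2-fluorophenyl)ethanone (K2CO3, DMAc, 120 °C) gives 1-[5-bromo-2-(2,4-dibromo-6-methoxyphenoxy)phenyl]ethanone F4. Baeyer–Villiger oxidation with mCPBA and TFA in CH2Cl2, in which no hydride is available and aryl migrates in preference to methyl, gives 5-bromo-2-(2,4-dibromo-6-methoxyphenoxy)phenyl acetate F5. Methanolysis (K2CO3, MeOH) then gives 6.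

Step 2. Substitution by a phenoxide flanked by bromine and methoxy may be sluggish, and the aldehyde may degrade at the temperature then required. The fallback sets out from 2 and returns at 6, bypassing steps 2 and 3. The more electrophilic 4-bromo-1-fluoro-2-nitrobenzene undergoes SNAr with 2 (K2CO3, DMF, 80 °C) to give 1,5-dibromo-2-(4-bromo-2-nitrophenoxy)-3-methoxybenzene F6. Reduction with Fe powder and NH4Cl gives 5-bromo-2-(2,4-dibromo-6-methoxyphenoxy)aniline F7. Diazotisation with NaNO2 in aqueous H2SO4 at 0 °C gives 5-bromo-2-(2,4-dibromo-6-methoxyphenoxy)benzenediazonium hydrogensulfate F8, and hydroxy-dediazoniation with Cu2O and Cu(NO3)2 in water at rt should give phenol 6.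

**Further compounds**

F1 | step 7 | 1,2,3-tribromo-4-(4-bromo-2-nitrophenoxy)-5-(2,4-dibromo-6-methoxyphenoxy)benzene | COc1cc(Br)cc(Br)c1Oc1cc(Br)c(Br)c(Br)c1Oc1ccc(Br)cc1[N+](=O)[O-]
F2 | step 7 | 5-bromo-2-[2,3,4-tribromo-6-(2,4-dibromo-6-methoxyphenoxy)phenoxy]aniline | COc1cc(Br)cc(Br)c1Oc1cc(Br)c(Br)c(Br)c1Oc1ccc(Br)cc1N
F3 | step 7 | 5-bromo-2-[2,3,4-tribromo-6-(2,4-dibromo-6-methoxyphenoxy)phenoxy]benzenediazonium 4-methylbenzenesulfonate | COc1cc(Br)cc(Br)c1Oc1cc(Br)c(Br)c(Br)c1Oc1ccc(Br)cc1[N+]#N.Cc1ccc(cc1)S(=O)(=O)[O-]
F4 | step 3 | 1-[5-bromo-2-(2,4-dibromo-6-methoxyphenoxy)phenyl]ethanone | COc1cc(Br)cc(Br)c1Oc1ccc(Br)cc1C(C)=O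
F5 | step 3 | 5-bromo-2-(2,4-dibromo-6-methoxyphenoxy)phenyl acetate | COc1cc(Br)cc(Br)c1Oc1ccc(Br)cc1OC(C)=O
F6 | step 2 | 1,5-dibromo-2-(4-bromo-2-nitrophenoxy)-3-methoxybenzene | COc1cc(Br)cc(Br)c1Oc1ccc(Br)cc1[N+](=O)[O-]
F7 | step 2 | 5-bromo-2-(2,4-dibromo-6-methoxyphenoxy)aniline | COc1cc(Br)cc(Br)c1Oc1ccc(Br)cc1N
F8 | step 2 | 5-bromo-2-(2,4-dibromo-6-methoxyphenoxy)benzenediazonium hydrogensulfate | COc1cc(Br)cc(Br)c1Oc1ccc(Br)cc1[N+]#N.OS(=O)(=O)[O-]
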